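(The numbers in the tables were computed on assumed constants; scatter was added.)

The dawn run at 55 °C stood at 61 % Pdt after 8.00 d, and the noon run, the flask asked about, at 66 %, with 37 % and 36 % of the Sbt still there. Two chemists read that stall differently.

| flask | Sbt | Rgt | Cat | temperature | remark | time |
|---|---|---|---|---|---|---|
| noon | 31 mM | 46.5 mM | 0.24 mM | 60 °C | the very flask that is asked about, followed so far |  |
| dawn | 31 mM | 46.5 mM | 0.24 mM | 55 °C | run made earlier |  |
| flask | 31 mM | 46.5 mM | 0.24 mM | 60 °C |  | 8.0 d |

| run | time / d | Pdt / % | Sbt / % |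
|---|---|---|---|
| noon | 2.08 | 46 | 51 |
| noon | 4.00 | 58 | 40 |
| noon | 6.00 | 61 | 40 |
| noon | 8.00 | 66 | 36 |
| dawn | 2.08 | 40 | 60 |
| dawn | 4.00 | 52 | 51 |
| dawn | 6.00 | 63 | 38 |
| dawn | 8.00 | 61 | 37 |

(scatter of a reading: 2 percentage points)

- elm: change nothing and wait 4.0 d more
- oak: at 8.0 d add Cat, 100 % of the amount charged, then wait 4.0 d
- cedar: at 8.0 d raise the temperature by 15 K, then wait 4.0 d
- ash: at 8.0 d add Rgt, 100 % of the amount charged, then wait 4.0 d
- alder: at 8.0 d take out 90 % of the Pdt then present, then wait 4.0 d

- what is taken out of Pdt is counted as made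
- the earlier runs were read with a standard deviation of 2 percentage points
- what may be going on: Rgt + Cat -> Imd; Sbt + Imd <-> Imd2; Imd2 -> Cat + Pdt; Rgt + Imd -> Zed
- additions bring no volume worth counting

- Pdt, in percent of the Sbt first charged, at 8.0 d
- which option adds most Pdt ("none" when 2 percentage points or less is all one gets) (elm / oak / cedar / ash / alder / none)
- Pdt present, with what was taken out counted in, in percent of the Sbt first charged, after oak
- Pdt present, with what was taken out counted in, in percent of the Sbt first charged, after cedar

The first chemist calls it an equilibrium. The noon flask's last readings give Pdt over Sbt of 1.83. If 90 % of the Pdt is taken out and the flask refills to that ratio, alder ends near 86.9 %, and oak gives nothing.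

The second chemist made the forecast, and says the stall “points to catalyst death”. It puts the noon flask at 65 % now (63 % to 67 %) and picks oak: “Fresh Cat restarts turnover”, to 84 % (76 % to 91 %), while cedar gives 68 % (65 % to 72 %).

My own reckoning takes the same side but differs on the number. At the board, Imd has two roads: on with Sbt towards Pdt, or off with Rgt to Zed. So the Pdt made per Cat lost goes with [Sbt]/[Rgt]. A round takes one of each, so [Rgt] minus [Sbt] stays near 15.5 mM. Adding up along the run gives the Cat budget, the sum of Pdt made and that difference times ln(charged [Sbt]/present [Sbt]), which grows in step with the Cat charged. The noon readings at 8.00 d put it at 36.3 mM, within their scatter, which makes the selectivity factor 151.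

Oak doubles the budget to 72.6 mM. Reaching the forecast's 84 % costs 54.4 mM, less than that budget, so my figure stands higher. Putting 31 mM for the Pdt term puts the point where the doubled budget is spent near 93.2 %. I expect a little under it, since the noon flask stood at 58 % after 4.00 d, below its 66 % after 8.00 d.

The flask gives 64.1 % now. Oak adds 26 percentage points and reaches 90.3 %, which is 6.3 points above the forecast, while alder adds 0.98 points and cedar ends at 65.2 %.

    Rgt + Cat → Imd (k = 1610 /M/h, Ea = 49.0 kJ/mol)
    Sbt + Imd ⇌ Imd2 (K = 6.82 /M, k = 631 /M/h, Ea = 67.0 kJ/mol, ΔH = −4.00 kJ/mol)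
    Imd2 → Cat + Pdt (k = 19.4 /h, Ea = 89.0 kJ/mol)
    Rgt + Imd → Zed (k = 0.723 /M/h, Ea = 90.0 kJ/mol)
    (constants at 60 °C)

The equilibrium view keeps one place inside the round: Imd2 returns to Sbt + Imd at 92.5 /h, faster than the 19.4 /h at which it goes on to Pdt. Oak's 90.3 % cost 64.2 mM of the 72.6 mM. The neighbour flask holds 79 mM of Rgt, 2.55 equiv, with the same Cat and so the same budget, but its difference is 48.0 mM. It ended at 39.6 % Pdt with 60 % of its Sbt left, a cost of 36.8 mM against the 36.3 mM read from noon.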